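## Retrosynthetic overview

1. The target is the malonate diester of two identical (13E)-labda-7,13-dien-15-ol units (labdane numbering, C1–C20, is used throughout). It is cut at both ester C–O bonds to this alcohol and malonyl dichloride.
2. Ring B of the alcohol is made last by a two-carbon annulation. A C5 radical adds to CH2=CH–PPh3+ (which becomes C6 and C7), and the ylide that results closes onto a C8 methyl ketone, so C5–C6 and C7=C8 form in one operation and the alkene is fixed at C7.
3. Enabling feature: in ring B, C6 and C7 carry no substituent. C5 is a ring-A methine held between the quaternary C4 and C10, so it is best reached as a radical. C8 lies 1,4 to C5 (through C10–C9) and bears only the C17 methyl, so it maps onto an acetyl group on C9.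
4. The annulation precursor comes from 2,2,6-trimethylcyclohexanone (ring A). Its only enolisable carbon (C10) is allylated with a geraniol-derived allylic carbonate to set C10 and C9. The ring ketone then becomes the C5 radical precursor (an oxalate) and the vinyl group becomes the acetyl group.
5. Ring order: ring A is bought (it enters in step 3); ring B is closed in step 8.

Key step: step 8

Remark: the ring-A carbinol centre created in step 4 is carried as a mixture of epimers (left undefined in the SMILES) until step 8, where that carbon becomes a planar radical.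

## Route

Step 1
Reactants: 1 geraniol
Product: 2 tert-butyl{[(2E)-3,7-dimethylocta-2,6-dien-1-yl]oxy}diphenylsilane
Conditions: TBDPSCl, imidazole, CH2Cl2, 0 °C to rt
Reagents that add atoms: tert-butyl(chloro)diphenylsilane, CC(C)(C)[Si](Cl)(c1ccccc1)c1ccccc1
Why: Standard silylation of a primary allylic alcohol; the silyl ether should survive LiAlH4, aqueous PdCl2/CuCl, CsOH and the ylide of step 8.

Step 2
Reactants: 2 tert-butyl{[(2E)-3,7-dimethylocta-2,6-dien-1-yl]oxy}diphenylsilane
Product: 3 methyl (2E,6E)-8-[(tert-butyldiphenylsilyl)oxy]-6-methylocta-2,6-dien-1-yl carbonate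
Conditions: allyl methyl carbonate (excess), second-generation Hoveyda–Grubbs catalyst (3 mol %), CH2Cl2, 40 °C
Reagents that add atoms: allyl methyl carbonate, C=CCOC(=O)OC
Why: Olefin cross-metathesis at the remote 2-methylprop-1-enyl terminus (the C2=C3 alkene is more congested and deactivated by the allylic silyloxy group) should give the E-disubstituted alkene with loss of isobutene.

Step 3
Reactants: 4 2,2,6-trimethylcyclohexan-1-one, 3 methyl (2E,6E)-8-[(tert-butyldiphenylsilyl)oxy]-6-methylocta-2,6-dien-1-yl carbonate
Product: 6 (2R)-2-[(3S,6E)-8-[(tert-butyldiphenylsilyl)oxy]-6-methylocta-1,6-dien-3-yl]-2,6,6-trimethylcyclohexan-1-one, via lithium enolate 5 (not isolated)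
Conditions: LiN(SiMe3)2, THF, 0 °C; then 3, [Ir(cod)Cl]2 (2 mol %), binaphthol-derived N,N-bis(1-phenylethyl)phosphoramidite (4 mol %, the antipode that gives the C9 configuration shown), LiCl, THF, rt
Reagents that add atoms: none
Why: Iridium-catalysed branched-selective asymmetric allylic alkylation of the single, fully substituted enolate 5 (C10 is the only enolisable carbon of 4): attack at the substituted allyl terminus sets C9 under ligand control, and the enolate face that keeps the C20 methyl anti to H9 sets the quaternary C10.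

Step 4
Reactants: 6 (2R)-2-[(3S,6E)-8-[(tert-butyldiphenylsilyl)oxy]-6-methylocta-1,6-dien-3-yl]-2,6,6-trimethylcyclohexan-1-one
Product: 7 (2R)-2-[(3S,6E)-8-[(tert-butyldiphenylsilyl)oxy]-6-methylocta-1,6-dien-3-yl]-2,6,6-trimethylcyclohexan-1-ol (both C1 epimers)
Conditions: LiAlH4, THF, 0 °C to reflux; aqueous potassium sodium tartrate (KNaC4H4O6) work-up
Reagents that add atoms: none
Why: Hydride reduction of the hindered, non-enolisable ring ketone; the carbinol centre (C5) should form as an epimer mixture, which is harmless because C5 becomes a radical in step 8.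

Step 5
Reactants: 7 (2R)-2-[(3S,6E)-8-[(tert-butyldiphenylsilyl)oxy]-6-methylocta-1,6-dien-3-yl]-2,6,6-trimethylcyclohexan-1-ol (both C1 epimers)
Product: 8 methyl (2R)-2-[(3S,6E)-8-[(tert-butyldiphenylsilyl)oxy]-6-methylocta-1,6-dien-3-yl]-2,6,6-trimethylcyclohexyl oxalate
Conditions: ClC(O)CO2Me, Et3N, DMAP, CH2Cl2, 0 °C to rt
Reagents that add atoms: methyl chlorooxoacetate, COC(=O)C(=O)Cl
Why: Acylation of the hindered secondary alcohol by a small, highly electrophilic acid chloride; no stereocentre is touched.

Step 6
Reactants: 8 methyl (2R)-2-[(3S,6E)-8-[(tert-butyldiphenylsilyl)oxy]-6-methylocta-1,6-dien-3-yl]-2,6,6-trimethylcyclohexyl oxalate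
Product: 9 methyl (2R)-2-[(3R,6E)-8-[(tert-butyldiphenylsilyl)oxy]-6-methyl-2-oxooct-6-en-3-yl]-2,6,6-trimethylcyclohexyl oxalate
Conditions: PdCl2 (10 mol %), CuCl, O2 (1 atm), DMF/H2O 7:1, rt
Reagents that add atoms: water, O
Why: Tsuji–Wacker oxidation; Markovnikov oxypalladation of the only monosubstituted alkene should give the C8 methyl ketone while the trisubstituted alkene and C9 stay untouched under near-neutral conditions.

Step 7
Reactants: 9 methyl (2R)-2-[(3R,6E)-8-[(tert-butyldiphenylsilyl)oxy]-6-methyl-2-oxooct-6-en-3-yl]-2,6,6-trimethylcyclohexyl oxalate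
Product: 10 caesium (2R)-2-[(3R,6E)-8-[(tert-butyldiphenylsilyl)oxy]-6-methyl-2-oxooct-6-en-3-yl]-2,6,6-trimethylcyclohexyl oxalate
Conditions: CsOH·H2O (1.0 equiv), THF/H2O, rt, then evaporation
Reagents that add atoms: caesium hydroxide, [Cs+].[OH-]
Why: Selective saponification of the unhindered methyl ester of the mixed oxalate (the hindered alkyl oxalate linkage stays) should give the caesium alkyl oxalate used as radical precursor.

Step 8
Reactants: 10 caesium (2R)-2-[(3R,6E)-8-[(tert-butyldiphenylsilyl)oxy]-6-methyl-2-oxooct-6-en-3-yl]-2,6,6-trimethylcyclohexyl oxalate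
Product: 13 tert-butyl{[(13E)-labda-7,13-dien-15-yl]oxy}diphenylsilane (trans-fused), via C5 radical 11 (not isolated), via phosphorus ylide 12 (not isolated)
Conditions: CH2=CHPPh3Br (2 equiv), [Ir{dF(CF3)ppy}2(dtbbpy)]PF6 (2 mol %), anhydrous DMSO, 450 nm LEDs, 50 °C
Reagents that add atoms: vinyltriphenylphosphonium bromide, C=C[P+](c1ccccc1)(c1ccccc1)c1ccccc1.[Br-]
Why: Proposed new method: the photoexcited iridium complex oxidises the oxalate of 10, two molecules of CO2 leave, and the secondary C5 radical 11 adds to the unsubstituted CH2 terminus of the vinylphosphonium salt; the α-phosphonio radical is reduced by the reduced photocatalyst to ylide 12 (radical–polar crossover), which closes ring B by intramolecular Wittig olefination of the C8 methyl ketone. The closest known reaction types are the photocatalytic three-component olefination of carboxylate-derived radicals with vinylphosphonium salts and aldehydes, and the anionic cyclohexene annulation of ω-oxo carbanions with vinyltriphenylphosphonium bromide; new here are the alcohol-derived (oxalate) radical at a doubly neopentylic carbon and the ring-forming Wittig step on a ketone. Ring B closes by attack of the ylide carbon C7 on the C8 carbonyl (6-exo-trig, then oxaphosphetane collapse), which puts the double bond at C7=C8 and nowhere else. The only new stereocentre is C5: C6 must enter on the ring-A face of the C20 methyl, anti to the C9 branch (the larger group on C10), through the chair that carries this branch axial, and this becomes the trans ring fusion after closure. C9 and C10 stay as set because the ylide, which is less basic than the ketone enolate, should add to the ketone rather than deprotonate it. The step also needs the radical to take the strongly electrophilic vinylphosphonium salt (in excess) in preference to 6-exo attack on the fully substituted C13 of the side-chain alkene, and the photocatalyst to leave the trisubstituted alkene alone, which lies well above the oxalate in oxidation potential.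

Step 9
Reactants: 13 tert-butyl{[(13E)-labda-7,13-dien-15-yl]oxy}diphenylsilane
Product: 14 (13E)-labda-7,13-dien-15-ol
Conditions: n-Bu4NF, THF, rt
Reagents that add atoms: none
Why: Fluoride-mediated cleavage of the silyl ether; no stereocentre or alkene is affected.

Step 10
Reactants: 14 (13E)-labda-7,13-dien-15-ol (2 equiv)
Product: 16 bis[(13E)-labda-7,13-dien-15-yl] malonate (target CNP0113044.1), via mono-ester acid chloride 15 (not isolated)
Conditions: malonyl dichloride (0.5 equiv), pyridine, CH2Cl2, 0 °C to rt
Reagents that add atoms: malonyl dichloride, O=C(Cl)CC(Cl)=O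
Why: Double acylation of the primary allylic alcohol by the diacid chloride should give the symmetrical diester without touching any stereocentre.

## Compound list

1 | geraniol, (2E)-3,7-dimethylocta-2,6-dien-1-ol | CC(C)=CCC/C(C)=C/CO | starting material
2 | tert-butyl{[(2E)-3,7-dimethylocta-2,6-dien-1-yl]oxy}diphenylsilane | CC(C)=CCC/C(C)=C/CO[Si](c1ccccc1)(c1ccccc1)C(C)(C)C | intermediate
3 | methyl (2E,6E)-8-[(tert-butyldiphenylsilyl)oxy]-6-methylocta-2,6-dien-1-yl carbonate | COC(=O)OC/C=C/CC/C(C)=C/CO[Si](c1ccccc1)(c1ccccc1)C(C)(C)C | intermediate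
4 | 2,2,6-trimethylcyclohexan-1-one | CC1CCCC(C)(C)C1=O | starting material
5 | lithium 2,6,6-trimethylcyclohex-1-en-1-olate | [Li+].[O-]C1=C(C)CCCC1(C)C | intermediate
6 | (2R)-2-[(3S,6E)-8-[(tert-butyldiphenylsilyl)oxy]-6-methylocta-1,6-dien-3-yl]-2,6,6-trimethylcyclohexan-1-one | O=C1C(C)(C)CCC[C@]1(C)[C@H](C=C)CC/C(C)=C/CO[Si](c1ccccc1)(c1ccccc1)C(C)(C)C | intermediate
7 | (2R)-2-[(3S,6E)-8-[(tert-butyldiphenylsilyl)oxy]-6-methylocta-1,6-dien-3-yl]-2,6,6-trimethylcyclohexan-1-ol, both C1 epimers | OC1C(C)(C)CCC[C@]1(C)[C@H](C=C)CC/C(C)=C/CO[Si](c1ccccc1)(c1ccccc1)C(C)(C)C | intermediate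
8 | methyl (2R)-2-[(3S,6E)-8-[(tert-butyldiphenylsilyl)oxy]-6-methylocta-1,6-dien-3-yl]-2,6,6-trimethylcyclohexyl oxalate, both C1 epimers | COC(=O)C(=O)OC1C(C)(C)CCC[C@]1(C)[C@H](C=C)CC/C(C)=C/CO[Si](c1ccccc1)(c1ccccc1)C(C)(C)C | intermediate
9 | methyl (2R)-2-[(3R,6E)-8-[(tert-butyldiphenylsilyl)oxy]-6-methyl-2-oxooct-6-en-3-yl]-2,6,6-trimethylcyclohexyl oxalate, both C1 epimers | COC(=O)C(=O)OC1C(C)(C)CCC[C@]1(C)[C@H](C(C)=O)CC/C(C)=C/CO[Si](c1ccccc1)(c1ccccc1)C(C)(C)C | intermediate
10 | caesium (2R)-2-[(3R,6E)-8-[(tert-butyldiphenylsilyl)oxy]-6-methyl-2-oxooct-6-en-3-yl]-2,6,6-trimethylcyclohexyl oxalate, both C1 epimers | [Cs+].[O-]C(=O)C(=O)OC1C(C)(C)CCC[C@]1(C)[C@H](C(C)=O)CC/C(C)=C/CO[Si](c1ccccc1)(c1ccccc1)C(C)(C)C | intermediate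
11 | secondary ring-A radical at C5 formed from 10 by loss of two CO2 (C9 and C10 as in 10) | [CH]1C(C)(C)CCC[C@]1(C)[C@H](C(C)=O)CC/C(C)=C/CO[Si](c1ccccc1)(c1ccccc1)C(C)(C)C | intermediate
12 | triphenylphosphonium ylide at C7: the C5 carbon of 11 extended by CH2–CH(–)–PPh3(+), C8 ketone intact, C6 syn to the C20 methyl | [CH-]([P+](c1ccccc1)(c1ccccc1)c1ccccc1)C[C@H]1C(C)(C)CCC[C@]1(C)[C@H](C(C)=O)CC/C(C)=C/CO[Si](c1ccccc1)(c1ccccc1)C(C)(C)C | intermediate
13 | tert-butyl{[(13E)-labda-7,13-dien-15-yl]oxy}diphenylsilane (5S,9S,10S; trans-fused) | CC1=CC[C@H]2C(C)(C)CCC[C@]2(C)[C@H]1CC/C(C)=C/CO[Si](c1ccccc1)(c1ccccc1)C(C)(C)C | intermediate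
14 | (13E)-labda-7,13-dien-15-ol, (2E)-3-methyl-5-[(1S,4aS,8aS)-2,5,5,8a-tetramethyl-1,4,4a,5,6,7,8,8a-octahydronaphthalen-1-yl]pent-2-en-1-ol | CC1=CC[C@H]2C(C)(C)CCC[C@]2(C)[C@H]1CC/C(C)=C/CO | intermediate
15 | (13E)-labda-7,13-dien-15-yl 3-chloro-3-oxopropanoate | CC1=CC[C@H]2C(C)(C)CCC[C@]2(C)[C@H]1CC/C(C)=C/COC(=O)CC(Cl)=O | intermediate
16 | bis[(13E)-labda-7,13-dien-15-yl] malonate (CNP0113044.1) | CC1=CC[C@H]2C(C)(C)CCC[C@]2(C)[C@H]1CC/C(C)=C/COC(=O)CC(=O)OC/C=C(\C)CC[C@H]1C(C)=CC[C@H]2C(C)(C)CCC[C@]12C | target

## Step count and risks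

Total steps: 10. Longest linear sequence: 10 steps (compounds 1 to 16; ketone 4 enters at step 3).

The three steps most likely to fail, each with its fallback:

First risk, step 8 (Proposed new method). What may go wrong: poor facial selectivity in the radical addition at C5, since either C10 substituent can sit axial on ring A and the cis-fused C5 epimer may form beside the wanted one (this is the least secure element of the route); slow loss of the second CO2 from the secondary alkoxycarbonyl radical; and protonation of the ylide or enolisation of the C8 ketone, with epimerisation at C9, ahead of ring closure. Fallback for step 8: it sets out from ketone 6 and comes back to the route at 13, uses known reactions only and makes the two bonds in separate operations. Oxidation of the vinyl group of 6 with PdCl2, CuCl and O2 in DMF/H2O should give the 1,4-diketone F1 and leave the hindered ring ketone untouched. Non-basic methylenation (Zn, CH2Br2, TiCl4, THF) of the unhindered acetyl group alone should give the isopropenyl ketone F2 without epimerisation at C9. Allylmagnesium bromide should then add to the hindered ring ketone to give the tertiary homoallylic alcohol F3 as either C5 epimer. Ring-closing metathesis with the second-generation Grubbs catalyst between the allyl and isopropenyl groups should close ring B to the 5-hydroxy silyl ether F4 and release ethene. Acylation (KN(SiMe3)2, then ClC(O)CO2Me) should give the methyl oxalate F5 and this is reduced with Bu3SnH and AIBN in toluene at reflux. The ring-fusion C5 radical should take hydrogen on the α face, opposite the axial C20 and C19 methyls, to give trans-fused 13.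

Second risk, step 3. What may go wrong: sluggish reaction of the hindered, fully substituted enolate with the iridium allyl complex, weak diastereocontrol at the quaternary C10, or attack at the unsubstituted allyl terminus. Fallback for step 3: it sets out from 3 and 4 and comes back to the route at 6, replacing the metal-catalysed allylation by a Claisen rearrangement. Methanolysis of carbonate 3 (K2CO3, MeOH) should give the allylic alcohol F6 and this is converted (MsCl, Et3N, CH2Cl2, −20 °C) into the mesylate F7 that is used crude. Ketone 4 is deprotonated with KH in THF/HMPA to the potassium enolate F8 (not isolated). This enolate should be O-alkylated by the mesylate to the allyl enol ether F9 on account of the hard leaving group, the dissociated potassium enolate and the hindered enolate carbon. Thermal Claisen rearrangement (toluene, 150 °C, sealed tube) through the chair transition state of the E-allyl unit should place the C20 methyl anti to H9, which is the relative configuration of 6. The product forms as a racemate, so the mirror image F10 of ketone 6 is removed by preparative chromatography on a chiral stationary phase.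

Third risk, step 6. What may go wrong: hydrolysis of the mixed oxalate under the aqueous PdCl2/CuCl conditions, and slow or poorly regioselective oxypalladation of the vinyl group beside the quaternary centre. Fallback for step 6: it sets out from 6 and comes back to the route at 9, hydrating the alkene without palladium and before the oxalate is installed. Oxymercuration–demercuration of 6 (Hg(OAc)2, 1.0 equiv, THF/H2O; then NaBH4, NaOH, 0 °C) should give the Markovnikov secondary alcohol F11 because the monosubstituted alkene should react ahead of the trisubstituted one, which is retarded by its allylic silyloxy group, while the hindered ring ketone is left alone. Silylation (TESOTf, 2,6-lutidine, CH2Cl2) should give the triethylsilyl ether F12 and LiAlH4 should then reduce the ring ketone to the ring alcohol F13 as a mixture of epimers. Acylation with methyl chlorooxoacetate (Et3N, DMAP) should give the oxalate F14 from which PPTS in MeOH should remove only the triethylsilyl group. This leaves the hydroxy oxalate F15 for Dess–Martin oxidation to 9.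

Further compounds

F1 | step 8 | (2R)-2-[(3R,6E)-8-[(tert-butyldiphenylsilyl)oxy]-6-methyl-2-oxooct-6-en-3-yl]-2,6,6-trimethylcyclohexan-1-one | O=C1C(C)(C)CCC[C@]1(C)[C@H](C(C)=O)CC/C(C)=C/CO[Si](c1ccccc1)(c1ccccc1)C(C)(C)C
F2 | step 8 | isopropenyl ketone: 6 with the vinyl group replaced by prop-1-en-2-yl (C9 and C10 as in 6) | O=C1C(C)(C)CCC[C@]1(C)[C@H](C(C)=C)CC/C(C)=C/CO[Si](c1ccccc1)(c1ccccc1)C(C)(C)C
F3 | step 8 | tertiary homoallylic alcohol: 1-allyl adduct of F2 at the ring carbonyl (either C1 epimer) | OC1(CC=C)C(C)(C)CCC[C@]1(C)[C@H](C(C)=C)CC/C(C)=C/CO[Si](c1ccccc1)(c1ccccc1)C(C)(C)C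
F4 | step 8 | tert-butyl{[(13E)-5-hydroxylabda-7,13-dien-15-yl]oxy}diphenylsilane (either C5 epimer) | CC1=CCC2(O)C(C)(C)CCC[C@]2(C)[C@H]1CC/C(C)=C/CO[Si](c1ccccc1)(c1ccccc1)C(C)(C)C
F5 | step 8 | methyl oxalate of F4 | CC1=CCC2(OC(=O)C(=O)OC)C(C)(C)CCC[C@]2(C)[C@H]1CC/C(C)=C/CO[Si](c1ccccc1)(c1ccccc1)C(C)(C)C
F6 | step 3 | (2E,6E)-8-[(tert-butyldiphenylsilyl)oxy]-6-methylocta-2,6-dien-1-ol | OC/C=C/CC/C(C)=C/CO[Si](c1ccccc1)(c1ccccc1)C(C)(C)C
F7 | step 3 | (2E,6E)-8-[(tert-butyldiphenylsilyl)oxy]-6-methylocta-2,6-dien-1-yl methanesulfonate | CS(=O)(=O)OC/C=C/CC/C(C)=C/CO[Si](c1ccccc1)(c1ccccc1)C(C)(C)C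
F8 | step 3 | potassium 2,6,6-trimethylcyclohex-1-en-1-olate | [K+].[O-]C1=C(C)CCCC1(C)C
F9 | step 3 | allyl enol ether: 1-{[(2E,6E)-8-[(tert-butyldiphenylsilyl)oxy]-6-methylocta-2,6-dien-1-yl]oxy}-2,6,6-trimethylcyclohex-1-ene | CC1=C(OC/C=C/CC/C(C)=C/CO[Si](c2ccccc2)(c2ccccc2)C(C)(C)C)C(C)(C)CCC1
F10 | step 3 | mirror image of 6, (2S)-2-[(3R,6E)-8-[(tert-butyldiphenylsilyl)oxy]-6-methylocta-1,6-dien-3-yl]-2,6,6-trimethylcyclohexan-1-one | O=C1C(C)(C)CCC[C@@]1(C)[C@@H](C=C)CC/C(C)=C/CO[Si](c1ccccc1)(c1ccccc1)C(C)(C)C
F11 | step 6 | secondary alcohol: 6 with the vinyl group hydrated to 1-hydroxyethyl (carbinol epimers) | O=C1C(C)(C)CCC[C@]1(C)[C@H](C(C)O)CC/C(C)=C/CO[Si](c1ccccc1)(c1ccccc1)C(C)(C)C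
F12 | step 6 | triethylsilyl ether of F11 | O=C1C(C)(C)CCC[C@]1(C)[C@H](C(C)O[Si](CC)(CC)CC)CC/C(C)=C/CO[Si](c1ccccc1)(c1ccccc1)C(C)(C)C
F13 | step 6 | ring alcohol from reduction of F12 (epimers) | OC1C(C)(C)CCC[C@]1(C)[C@H](C(C)O[Si](CC)(CC)CC)CC/C(C)=C/CO[Si](c1ccccc1)(c1ccccc1)C(C)(C)C
F14 | step 6 | methyl oxalate of F13 | COC(=O)C(=O)OC1C(C)(C)CCC[C@]1(C)[C@H](C(C)O[Si](CC)(CC)CC)CC/C(C)=C/CO[Si](c1ccccc1)(c1ccccc1)C(C)(C)C
F15 | step 6 | hydroxy oxalate: F14 without the triethylsilyl group | COC(=O)C(=O)OC1C(C)(C)CCC[C@]1(C)[C@H](C(C)O)CC/C(C)=C/CO[Si](c1ccccc1)(c1ccccc1)C(C)(C)C
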